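The route rests on disconnecting C6–C7 (germacrane locants), the bond shared by the ten-membered carbocycle and the α-methylene-γ-lactone ring. In the key step an acyclic (Z)-2-(bromomethyl)enoate carrying a (Z)-enal is reduced by CrCl2 to an allylchromium species whose γ-carbon C7 adds to the C6 aldehyde. One operation closes the macrocycle, sets C6 and C7 under control of the C8 stereocentre and, by attack of O6 on the C12 ester, closes the lactone. It exploits the homoallylic array O6–C6–C7–C11(=C13)–C12. The precursor is assembled from 2-deoxy-L-ribose (C7–C10 and C14, with the oxygens of C8 and C9), nerol (C1–C6, C15) and methyl acrylate (C11–C13).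

Key step: step 14

Remark: locants are those of the germacrane skeleton of the target (C6 bears the lactone oxygen, C7 is the ring-fusion carbon, C12 the lactone carbonyl, C13 the exocyclic methylene, C14 the ester carbon on C10, C15 the methyl on C4); 2-deoxy-L-ribose, nerol, methyl acrylate and angelic acid are taken as commercial.

Step 1
Reactants: 1 2-deoxy-L-ribose
Product: 2 2-deoxy-L-ribono-1,4-lactone
Conditions: Br2, BaCO3, H2O, rt
Reagents that add atoms: none
Why: Bromine water oxidises the lactol carbon of the aldose to the acid level and the five-membered lactone closes on O4 (aldose-to-aldonolactone oxidation), leaving the future C8 and C9 stereocentres untouched.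

Step 2
Reactants: 2 2-deoxy-L-ribono-1,4-lactone
Product: 4 (4R,5S)-4-(tert-butyldimethylsilyloxy)-5-[(triethylsilyloxy)methyl]oxolan-2-one, via primary TES ether 3 (not isolated)
Conditions: TESCl (1.05 equiv), imidazole, DMF, −40 °C; then TBSCl, imidazole, rt
Reagents that add atoms: chlorotriethylsilane, CC[Si](Cl)(CC)CC; tert-butyldimethylsilyl chloride, CC(C)(C)[Si](C)(C)Cl
Why: Silyl ether formation is stepwise, the primary hydroxyl reacting first with TESCl at low temperature and the secondary one then taking TBS, so that O7, O9 and later O8 can be unmasked independently.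

Step 3
Reactants: 5 nerol
Product: 6 neryl 4-methoxybenzyl ether
Conditions: NaH, PMBCl, Bu4NI (cat.), THF/DMF, 0 °C to rt
Reagents that add atoms: 4-methoxybenzyl chloride, COc1ccc(CCl)cc1
Why: Williamson ether synthesis gives a base-stable group that can later be removed oxidatively without touching silyl ethers or an allylic bromide.

Step 4
Reactants: 6 neryl 4-methoxybenzyl ether
Product: 8 (4Z)-6-[(4-methoxybenzyl)oxy]-4-methylhex-4-enal, via vicinal diol 7 (not isolated)
Conditions: K2OsO4·2H2O (1 mol %), NMO, acetone/H2O, 0 °C; then NaIO4, rt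
Reagents that add atoms: N-methylmorpholine N-oxide, C[N+]1([O-])CCOCC1; water, O
Why: Catalytic osmylation should attack the electron-richer terminal trisubstituted alkene in preference to the alkene deactivated by the allylic ether oxygen, and periodate glycol cleavage then releases the C1 aldehyde and acetone without affecting the Z-alkene.

Step 5
Reactants: 4 silylated lactone; 8 aldehyde
Product: 9 aldol adduct (3,4-trans lactone; both carbinol epimers)
Conditions: LiN(iPr)2, THF, −78 °C; then 8; AcOH quench at −78 °C
Reagents that add atoms: none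
Why: Aldol addition of the lactone lithium enolate forms the C10–C1 bond with the aldehyde entering anti to the C9 silyloxy group, and the two new centres need no control because both are removed in step 6.

Step 6
Reactants: 9 aldol adduct
Product: 11 (E)-alkylidene lactone (C1=C10 formed; O9 TBS; O7 TES; O6 PMB), via mesylate 10 (not isolated)
Conditions: MsCl, Et3N, CH2Cl2, 0 °C; then DBU, rt
Reagents that add atoms: none
Why: Mesylation and DBU-induced E1cB elimination give the conjugated alkylidene lactone, for which the E isomer (C2 cis to C9, trans to the carbonyl, as the target requires) is the more stable and expected major product, mesylate being a far better leaving group than the ring silyloxy group.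

Step 7
Reactants: 11 (E)-alkylidene lactone
Product: 13 seco hydroxy ester (C14 methyl ester; free 8-OH), via lithium carboxylate 12 (not isolated)
Conditions: LiOH·H2O (1.1 equiv), THF/H2O, 0 °C; concentrate; MeI, DMF, 0 °C to rt; used at once
Reagents that add atoms: lithium hydroxide, [Li+].[OH-]; iodomethane, CI
Why: Hydroxide opens the lactone by acyl–oxygen cleavage, so C8 keeps its configuration, and SN2 methylation of the carboxylate under neutral conditions gives the methyl ester, which is kept cold and used directly to avoid relactonisation.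

Step 8
Reactants: 13 seco hydroxy ester
Product: 14 tris-silyl ether (O8 TES)
Conditions: TESOTf, 2,6-lutidine, CH2Cl2, −78 °C
Reagents that add atoms: triethylsilyl trifluoromethanesulfonate, CC[Si](CC)(CC)OS(=O)(=O)C(F)(F)F
Why: Silylation with the triflate at −78 °C is much faster than relactonisation and makes O8 a poor leaving group, which matters because an acyloxy group at C8 would be eliminated from the later allylmetal intermediate.

Step 9
Reactants: 14 tris-silyl ether
Product: 15 C7 aldehyde
Conditions: (COCl)2, DMSO, CH2Cl2, −78 to −40 °C; then Et3N, −78 to 0 °C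
Reagents that add atoms: none
Why: Under Swern conditions a primary triethylsilyl ether is cleaved by the chlorosulfonium reagent and oxidised directly to the aldehyde, whereas secondary TES, TBS and PMB ethers are retained, so C7 is unmasked and oxidised in one operation.

Step 10
Reactants: 15 C7 aldehyde; 16 methyl acrylate
Product: 17 Morita–Baylis–Hillman adduct (both C7 carbinol epimers)
Conditions: DABCO (1 equiv), 16 (excess), 1,4-dioxane/H2O, rt
Reagents that add atoms: none
Why: Morita–Baylis–Hillman reaction, in which the DABCO-derived acrylate enolate adds to the electrophilic α-silyloxy aldehyde and loss of the amine gives the α-methylene-β-hydroxy ester, whose C7 carbinol centre becomes sp2 in step 11.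

Step 11
Reactants: 17 Morita–Baylis–Hillman adduct
Product: 18 (Z)-allylic bromide
Conditions: NBS, Me2S, CH2Cl2, 0 °C to rt
Reagents that add atoms: N-bromosuccinimide, O=C1CCC(=O)N1Br
Why: Activation of the allylic alcohol as an alkoxysulfonium ion (Corey–Kim-type reagent) and SN2′ attack of bromide give the transposed primary bromide, with C8 cis to CH2Br as is general for such adducts.

Step 12
Reactants: 18 (Z)-allylic bromide
Product: 19 C6 allylic alcohol
Conditions: DDQ, CH2Cl2/pH 7 buffer, 0 °C
Reagents that add atoms: none
Why: DDQ oxidises the electron-rich benzyl ether to an oxocarbenium ion that the buffer hydrolyses, a neutral deprotection that leaves the allylic bromide, the silyl ethers and the enoates intact.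

Step 13
Reactants: 19 C6 allylic alcohol
Product: 20 (Z)-enal allylic bromide
Conditions: TEMPO (10 mol %), PhI(OAc)2, CH2Cl2, rt
Reagents that add atoms: none
Why: TEMPO-catalysed oxoammonium oxidation converts the primary allylic alcohol into the enal without over-oxidation or Z to E isomerisation and does not affect the allylic bromide.

Step 14
Reactants: 20 (Z)-enal allylic bromide
Product: 22 macrolactone (6,12-olide; O8 TES; O9 TBS), via seco hydroxy ester 21 (not isolated)
Conditions: CrCl2 (10 equiv), THF, rt, slow addition of 20 (final 2 mM); aq. NH4Cl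
Reagents that add atoms: none
Why: Two equivalents of CrCl2 reduce the allylic bromide to a 2-(methoxycarbonyl)allylchromium species (trivalent chromium) that adds through its γ-carbon C7 to the C6 aldehyde in a closed six-membered chair-like transition state, and the chromium alkoxide of 21 then attacks the C12 methyl ester. The closest known reaction type is the chromium-mediated Barbier (Nozaki–Hiyama–Kishi) allylation of aldehydes with 2-(bromomethyl)acrylates followed by lactonisation, which is established for α-methylene-γ-butyrolactones and for closing ten-membered germacranolide rings. The ten-membered carbocycle closes by C6–C7 bond formation (10-exo-trig addition to the carbonyl, SE2′ at the allyl unit) and the γ-lactone then closes by 5-exo-trig acyl substitution at C12 with loss of methanol. C7 is controlled by the adjacent C8 stereocentre: allylic 1,3-strain places H8 in the plane of C7=C11, the bulky ring chain (C9) lies anti to the incoming aldehyde and the OTES group outside, so C6 should attack the face that gives 7S; C6 follows from C7 because C5 and C8 both sit equatorial in the chair, giving the anti adduct and hence the trans-fused lactone (6R). The allylchromium equilibrates its C7=C11 geometry by metallotropic shift, so the geometry of the bromide is not decisive. The step needs cyclisation over oligomerisation, γ- over α-attack and no 1,4-elimination: high dilution and the two Z-alkenes (C4=C5, C1=C10) that fold the chain favour ring closure, the cyclic transition state enforces γ-attack, and O8 is a silyl ether and therefore a poor leaving group.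

Step 15
Reactants: 22 macrolactone
Product: 23 C8 alcohol (O9 TBS)
Conditions: PPTS (cat.), MeOH/CH2Cl2, 0 °C to rt
Reagents that add atoms: none
Why: Acid-catalysed methanolysis cleaves the secondary triethylsilyl ether much faster than the hindered tert-butyldimethylsilyl ether, and the same mild acid completes lactone closure should any seco hydroxy ester remain.

Step 16
Reactants: 23 C8 alcohol; 24 angelic acid
Product: 25 8-O-angelate (O9 TBS)
Conditions: 24, 2,4,6-trichlorobenzoyl chloride, Et3N, toluene, rt; then 23, 75 °C
Reagents that add atoms: none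
Why: Acylation of the only free hydroxyl by the preformed mixed anhydride (Yamaguchi-type esterification run without a nucleophilic amine catalyst) should deliver the angelate without Z to E isomerisation to the tiglate.

Step 17
Reactants: 25 8-O-angelate
Product: 26 target, CNP0305372.1
Conditions: HF·pyridine, THF, 0 °C to rt
Reagents that add atoms: none
Why: Acidic fluoride cleaves the remaining silyl ether under non-basic conditions, which avoids acyl migration from O8 to O9, isomerisation of the angelate and conjugate addition to the α-methylene lactone.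

Compound list
1 | 2-deoxy-L-ribose, (3R,4S)-3,4,5-trihydroxypentanal (open-chain form drawn) | O=CC[C@@H](O)[C@@H](O)CO | starting material
2 | 2-deoxy-L-ribono-1,4-lactone, (4R,5S)-4-hydroxy-5-(hydroxymethyl)oxolan-2-one | O=C1C[C@@H](O)[C@H](CO)O1 | intermediate
3 | (4R,5S)-4-hydroxy-5-[(triethylsilyloxy)methyl]oxolan-2-one | O=C1C[C@@H](O)[C@H](CO[Si](CC)(CC)CC)O1 | intermediate
4 | (4R,5S)-4-(tert-butyldimethylsilyloxy)-5-[(triethylsilyloxy)methyl]oxolan-2-one | O=C1C[C@@H](O[Si](C)(C)C(C)(C)C)[C@H](CO[Si](CC)(CC)CC)O1 | intermediate
5 | nerol, (2Z)-3,7-dimethylocta-2,6-dien-1-ol | CC(C)=CCC/C(C)=C\CO | starting material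
6 | neryl 4-methoxybenzyl ether | CC(C)=CCC/C(C)=C\COCc1ccc(OC)cc1 | intermediate
7 | (6Z)-8-[(4-methoxybenzyl)oxy]-2,6-dimethyloct-6-ene-2,3-diol (racemic at C3) | CC(C)(O)C(O)CC/C(C)=C\COCc1ccc(OC)cc1 | intermediate
8 | (4Z)-6-[(4-methoxybenzyl)oxy]-4-methylhex-4-enal | O=CCC/C(C)=C\COCc1ccc(OC)cc1 | intermediate
9 | aldol adduct: lactone 4 bearing at C3, trans to the 4-silyloxy group, a (4Z)-1-hydroxy-6-[(4-methoxybenzyl)oxy]-4-methylhex-4-enyl group (carbinol epimers) | O=C1[C@H](C(O)CC/C(C)=C\COCc2ccc(OC)cc2)[C@@H](O[Si](C)(C)C(C)(C)C)[C@H](CO[Si](CC)(CC)CC)O1 | intermediate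
10 | methanesulfonate of 9 | O=C1[C@H](C(OS(C)(=O)=O)CC/C(C)=C\COCc2ccc(OC)cc2)[C@@H](O[Si](C)(C)C(C)(C)C)[C@H](CO[Si](CC)(CC)CC)O1 | intermediate
11 | (3E,4R,5S)-4-(tert-butyldimethylsilyloxy)-3-{(4Z)-6-[(4-methoxybenzyl)oxy]-4-methylhex-4-enylidene}-5-[(triethylsilyloxy)methyl]oxolan-2-one | O=C1/C(=C/CC/C(C)=C\COCc2ccc(OC)cc2)[C@@H](O[Si](C)(C)C(C)(C)C)[C@H](CO[Si](CC)(CC)CC)O1 | intermediate
12 | lithium carboxylate of the ring-opened acid (free 8-OH) | [Li+].[O-]C(=O)/C(=C/CC/C(C)=C\COCc1ccc(OC)cc1)[C@@H](O[Si](C)(C)C(C)(C)C)[C@H](CO[Si](CC)(CC)CC)O | intermediate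
13 | methyl (2E,6Z)-2-[(1R,2S)-1-(tert-butyldimethylsilyloxy)-2-hydroxy-3-(triethylsilyloxy)propyl]-8-[(4-methoxybenzyl)oxy]-6-methylocta-2,6-dienoate | COC(=O)/C(=C/CC/C(C)=C\COCc1ccc(OC)cc1)[C@@H](O[Si](C)(C)C(C)(C)C)[C@H](CO[Si](CC)(CC)CC)O | intermediate
14 | 8-O-triethylsilyl ether of 13 (O7 TES, O8 TES, O9 TBS, O6 PMB) | COC(=O)/C(=C/CC/C(C)=C\COCc1ccc(OC)cc1)[C@@H](O[Si](C)(C)C(C)(C)C)[C@H](CO[Si](CC)(CC)CC)O[Si](CC)(CC)CC | intermediate
15 | C7 aldehyde (O8 TES, O9 TBS, O6 PMB; C8 and C9 as in 13) | COC(=O)/C(=C/CC/C(C)=C\COCc1ccc(OC)cc1)[C@@H](O[Si](C)(C)C(C)(C)C)[C@H](C=O)O[Si](CC)(CC)CC | intermediate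
16 | methyl acrylate | C=CC(=O)OC | starting material
17 | Morita–Baylis–Hillman adduct: C7 carbinol (epimers) bearing the C11(=C13H2)–C12O2Me unit | COC(=O)/C(=C/CC/C(C)=C\COCc1ccc(OC)cc1)[C@@H](O[Si](C)(C)C(C)(C)C)[C@H](C(O)C(=C)C(=O)OC)O[Si](CC)(CC)CC | intermediate
18 | (Z)-2-(bromomethyl)enoate (C7=C11, C13 bromide; O6 PMB) | COC(=O)/C(=C/CC/C(C)=C\COCc1ccc(OC)cc1)[C@@H](O[Si](C)(C)C(C)(C)C)[C@H](/C=C(\CBr)C(=O)OC)O[Si](CC)(CC)CC | intermediate
19 | C6 allylic alcohol of 18 | COC(=O)/C(=C/CC/C(C)=C\CO)[C@@H](O[Si](C)(C)C(C)(C)C)[C@H](/C=C(\CBr)C(=O)OC)O[Si](CC)(CC)CC | intermediate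
20 | (Z)-enal (C6 aldehyde) carrying the C13 bromide, cyclisation precursor | COC(=O)/C(=C/CC/C(C)=C\C=O)[C@@H](O[Si](C)(C)C(C)(C)C)[C@H](/C=C(\CBr)C(=O)OC)O[Si](CC)(CC)CC | intermediate
21 | ring-closed seco hydroxy ester: ten-membered carbocycle with 6-OH and the C11(=C13H2)–C12O2Me group on C7 (present as its chromium alkoxide) | C=C(C(=O)OC)[C@H]1[C@H](O)/C=C(/C)CC/C=C(/C(=O)OC)[C@@H](O[Si](C)(C)C(C)(C)C)[C@H]1O[Si](CC)(CC)CC | intermediate
22 | macrolactone: target skeleton with O8 TES and O9 TBS (C6–C9 configured as in 26) | C=C1C(=O)O[C@@H]2/C=C(/C)CC/C=C(/C(=O)OC)[C@@H](O[Si](C)(C)C(C)(C)C)[C@@H](O[Si](CC)(CC)CC)[C@@H]12 | intermediate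
23 | 8-hydroxy macrolactone (O9 TBS) | C=C1C(=O)O[C@@H]2/C=C(/C)CC/C=C(/C(=O)OC)[C@@H](O[Si](C)(C)C(C)(C)C)[C@@H](O)[C@@H]12 | intermediate
24 | angelic acid, (2Z)-2-methylbut-2-enoic acid | C/C=C(/C)C(=O)O | starting material
25 | 8-O-angeloyl-9-O-TBS macrolactone | C=C1C(=O)O[C@@H]2/C=C(/C)CC/C=C(/C(=O)OC)[C@@H](O[Si](C)(C)C(C)(C)C)[C@@H](OC(=O)/C(C)=C\C)[C@@H]12 | intermediate
26 | CNP0305372.1: (1(10)E,4Z,6R,7S,8S,9R)-8-angeloyloxy-9-hydroxy-14-methoxycarbonyl germacra-1(10),4,11(13)-trien-6,12-olide | C=C1C(=O)O[C@@H]2/C=C(/C)CC/C=C(/C(=O)OC)[C@@H](O)[C@@H](OC(=O)/C(C)=C\C)[C@@H]12 | target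

Total step count: 17. Longest linear sequence: 15 steps (steps 1, 2 and 5–17 from 2-deoxy-L-ribose); steps 3 and 4 make the C1–C6 aldehyde from nerol.

Steps most likely to fail

Step 14. The cyclisation may lose to intermolecular coupling or to reductive loss of the allylmetal, or the aldehyde may attack the other face of C7 (the competing rotamer with the C8 oxygen anti), giving poor facial selectivity. The fallback sets out from 17 and returns at 22, generating the allylmetal by umpolung of an allylic acetate instead of by halide reduction. Acetylation of 17 (Ac2O, pyridine, DMAP) should give the allylic acetate F1, DDQ then frees the C6 alcohol F2, and TEMPO/PhI(OAc)2 gives the enal acetate F3. Pd(PPh3)4 (catalytic, zerovalent palladium) with InI in THF/DMF at high dilution turns the acetate, through a π-allylpalladium complex, into an allylindium species. This is softer, not Lewis acidic and less prone to elimination; it should add at C7 to the aldehyde and lactonise to 22.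

Step 10. The amine-catalysed addition to the hindered aldehyde may be slow enough for base-induced epimerisation at C8 or β-elimination of the C9 silyloxy group to compete. The fallback sets out from 15 and returns at 17 and makes no new isolated compound. The preformed [α-(methoxycarbonyl)vinyl]diisobutylaluminium (from methyl propiolate, iBu2AlH and N-methylmorpholine N-oxide in THF at 0 °C) is added to 15 under non-basic conditions; this vinylalumination should give 17 within hours.

Step 6. The elimination may give poor E/Z control at C1=C10, with some loss of the β-silyloxy group. The fallback sets out from 4, returns at 11 and replaces steps 5 and 6. C-phosphorylation of the lactone enolate (LiN(iPr)2 2.2 equiv, ClP(O)(OEt)2, THF, −78 °C to rt, through the enol phosphate) should give the α-(diethoxyphosphoryl) lactone F4. Horner–Wadsworth–Emmons olefination of F4 with aldehyde 8 (LiCl, DBU, MeCN) should then give 11 with the E-selectivity usual for stabilised phosphonates.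

Further compounds
F1 | step 14 | allylic acetate of 17 | COC(=O)/C(=C/CC/C(C)=C\COCc1ccc(OC)cc1)[C@@H](O[Si](C)(C)C(C)(C)C)[C@H](C(OC(C)=O)C(=C)C(=O)OC)O[Si](CC)(CC)CC
F2 | step 14 | C6 alcohol of the allylic acetate | COC(=O)/C(=C/CC/C(C)=C\CO)[C@@H](O[Si](C)(C)C(C)(C)C)[C@H](C(OC(C)=O)C(=C)C(=O)OC)O[Si](CC)(CC)CC
F3 | step 14 | (Z)-enal of the allylic acetate | COC(=O)/C(=C/CC/C(C)=C\C=O)[C@@H](O[Si](C)(C)C(C)(C)C)[C@H](C(OC(C)=O)C(=C)C(=O)OC)O[Si](CC)(CC)CC
F0 | step 10 | none | none
F4 | step 6 | α-(diethoxyphosphoryl) derivative of lactone 4 (3,4-trans drawn) | O=C1[C@H](P(=O)(OCC)OCC)[C@@H](O[Si](C)(C)C(C)(C)C)[C@H](CO[Si](CC)(CC)CC)O1
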